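Time is what this flask is asked about, and 3.0 min lies beyond the last reading of either earlier run, so I need something that stays constant over that gap.

| flask | X | remark | time |
|---|---|---|---|
| ochre | 1 M | run made earlier |  |
| blue | 1.5 M | run made earlier |  |
| flask | 2.0 M |  | 3.0 min |

- ochre (time / s: J / %, X / %): 25.0: 4.9, 92.2; 50.0: 12.2, 85.0; 80.0: 22.6, 72.2; 120: 33.0, 60.1
- blue (time / s: J / %, X / %): 25.0: 4.1, 94.9; 50.0: 9.4, 86.6; 80.0: 15.7, 80.8; 120: 23.8, 72.7

(scatter of a reading: 1 percentage point)

1. the J standing at 3.0 min, as a percentage of the X charged
2. the change that raises the amount of J at 3.0 min, in percent of the X charged most ("none" if none brings more than 2 percentage points) (maple / oak / none)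
3. amount of J at 3.0 min, in percent of the X charged, after maple

- given per volume of solution although it is solid: X
- the numbers in the tables scatter with a standard deviation of 1 percentage point
- at the start none of X is in solution

- maple: doubling the solubility of X, all else as stated
- oak: doubling the dissolution coefficient of X, all else as stated

Read as percentages, the two tables differ: at 120 s, ochre shows J at 33.0% and blue at 23.8%. Multiplied by their charges, they nearly meet, at 0.330 M and 0.357 M. From 50.0 s to 120 s, ochre gains 0.00297 M/s and blue 0.00309 M/s, close together despite different charges: zero order in the charge. I freeze their mean, 0.00303 M/s, and call it the feed, the steady molar rise of J while solid stands.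

Starting from the mean 0.344 M at 120 s, the feed carries J to 0.525 M, which is 26.3% of this flask's charge. If solubility sets the feed in proportion, maple doubles that to 52.6%. Oak, doubling the dissolution coefficient of X, I leave without a figure, because the feed as I read it from these runs gives me none for it.

The forecast gives 27%, above mine, names maple, and gives 54%. Its ground: “So the rate is zero order in solid, and solution held at a steady level by dissolution feeds the reaction.”

The flask gives 27.4%. Maple adds 27 percentage points, reaching 54.7%, and oak adds 26 points, close behind.

In these equations D is X in solution, Z is another product, and G, E, L and Q are species formed on the way.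

    G → J (k = 0.250 /s)
    L ⇌ Q (K = 13.0, k = 0.0180 /s)
    G → E (k = 0.00880 /s)
    E → Z (k = 0.0270 /s)
    D → G (k = 0.140 /s)
    X ⇌ D, rate k6*(cs6 - [D]) while solid is left; crystals form when [D] > cs6 (solubility = 0.770 M, k = 0.00450 /s)
    G ⇌ L (K = 1.20, k = 7.10 × 10⁻⁴ /s)

This flask is not at rest at 3.0 min: X stands at 69.8%, and J rises by 0.00323 M/s over the second half, against the feed of 0.00303 M/s. Reckoned at the feed, as an estimate, the charge of this flask lasts 11.0 min. Ten times the time, 30.0 min, brings J to 96.4%, a further 69 points, with X at 0% and Z at 3.39%.

In a second flask with 1.2 M of X and the same time, the feed's 0.525 M is 43.8% of that charge. The computed flask gives 45.6%.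

The numbers in the tables were generated by integration for substances that don't exist; scatter was added.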